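**Retrosynthetic overview**
1. The oxolane is closed last (O1–C2 bond) by acid-mediated cyclisation of a butane-1,4-diol that carries a benzylic carbinol; this triol comes from LiAlH4 reduction of a trans-3,4-disubstituted γ-lactone acetal.
2. Key disconnection: the oxolane C4–CH2(benzylic) bond and the C3–C(carbinol) bond are made in one three-component union of a lithiated 2-aryl-1,3-dithiane (the complete dihydrobenzofuran half), (5S)-5-(d-menthyloxy)furan-2(5H)-one and O-TIPS-isovanillin.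
3. Enabling feature: in the oxolane, C3 and C4 are adjacent CH centres that each carry a one-carbon branch and C5 is an OCH2, so C5–C4–C3–CH2OH is a furan-2(5H)-one at a higher oxidation level (C4 = β-carbon, C3 = α-carbon, CH2OH = carbonyl carbon, C5 = acetal carbon holding the auxiliary); the benzylic CH2 on C4 can therefore enter as a dithiane carbanion.
4. Dihydrobenzofuran half: an Evans syn-aldol of a 2,6-bis(MOM-oxy)arylacetyl oxazolidinone with O-TIPS-vanillin sets C3; the furan ring then closes (O1–C2) through either of two homotopic phenols, the remaining phenol is methylated, and ArCO2Me is taken to ArCHO and the dithiane.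
5. Ring order: both benzene rings are bought; the dihydrofuran ring of the benzofuran forms in step 8; the oxolane forms in step 18.

Key step: step 15

Assumption: the carbinol carbon created by the aldol trapping in step 15 is carried as a mixture of epimers (drawn without a descriptor in 28–30), because that centre is ionised and reset in step 18.

Step 1
Reactants: 1 methyl 4-bromo-3,5-dihydroxybenzoate
Product: 2 methyl 4-bromo-3,5-bis(methoxymethoxy)benzoate
Conditions: MOMCl, i-Pr2NEt, CH2Cl2, 0 °C → rt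
Reagents that add atoms: chloromethyl methyl ether COCCl
Why: Base-mediated O-alkylation of both phenols (MOM acetal protection); the groups are chosen because one acid treatment later removes both and triggers ring closure.

Step 2
Reactants: 2 methyl 4-bromo-3,5-bis(methoxymethoxy)benzoate; 3 benzyl bromoacetate
Product: 5 benzyl 2-[4-(methoxycarbonyl)-2,6-bis(methoxymethoxy)phenyl]acetate, via Reformatsky reagent 4 (not isolated)
Conditions: 3, Zn dust (TMSCl-activated), THF, 40 °C; then 2, Pd(dba)2 (cat.), Q-Phos (cat.), THF, 65 °C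
Reagents that add atoms: none
Why: Negishi-type coupling of a zinc ester enolate with the aryl bromide (Pd-catalysed ester α-arylation); the para ester assists oxidative addition into the doubly ortho-alkoxylated C–Br bond, the bulky electron-rich ligand is of the type used for hindered bromides, and the neutral zinc enolate leaves the methyl ester and MOM ethers alone.

Step 3
Reactants: 5 benzyl 2-[4-(methoxycarbonyl)-2,6-bis(methoxymethoxy)phenyl]acetate
Product: 6 2-[4-(methoxycarbonyl)-2,6-bis(methoxymethoxy)phenyl]acetic acid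
Conditions: H2 (1 atm), 10% Pd/C, EtOAc, rt
Reagents that add atoms: none
Why: Hydrogenolysis of the benzyl ester under neutral conditions, which frees the acid without touching the acid-labile MOM ethers or the methyl ester.

Step 4
Reactants: 6 2-[4-(methoxycarbonyl)-2,6-bis(methoxymethoxy)phenyl]acetic acid; 7 (S)-4-benzyl-1,3-oxazolidin-2-one
Product: 9 methyl 4-{2-[(4S)-4-benzyl-2-oxo-1,3-oxazolidin-3-yl]-2-oxoethyl}-3,5-bis(methoxymethoxy)benzoate, via mixed pivalic anhydride 8 (not isolated)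
Conditions: PivCl, Et3N, THF, −20 °C; then 7, LiCl, −20 °C → rt
Reagents that add atoms: none
Why: N-acylation of the oxazolidinone auxiliary through the mixed pivalic anhydride (LiCl/Et3N protocol), in which the hindered pivaloyl carbonyl steers attack to the arylacetyl carbonyl.

Step 5
Reactants: 10 vanillin (4-hydroxy-3-methoxybenzaldehyde)
Product: 11 3-methoxy-4-[tri(propan-2-yl)silyloxy]benzaldehyde
Conditions: TIPSCl, imidazole, DMF, rt
Reagents that add atoms: chlorotri(propan-2-yl)silane CC(C)[Si](Cl)(C(C)C)C(C)C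
Why: Phenol silylation; the TIPS aryl ether is chosen to withstand base, hydride, mild acid and organolithium steps and to leave with fluoride at the end.

Step 6
Reactants: 9 methyl 4-{2-[(4S)-4-benzyl-2-oxo-1,3-oxazolidin-3-yl]-2-oxoethyl}-3,5-bis(methoxymethoxy)benzoate; 11 3-methoxy-4-[tri(propan-2-yl)silyloxy]benzaldehyde
Product: 13 (4S)-4-benzyl-3-[(2S,3S)-3-hydroxy-2-[4-(methoxycarbonyl)-2,6-bis(methoxymethoxy)phenyl]-3-{3-methoxy-4-[tri(propan-2-yl)silyloxy]phenyl}propanoyl]-1,3-oxazolidin-2-one, via boron enolate 12 (not isolated)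
Conditions: n-Bu2BOTf, i-Pr2NEt, CH2Cl2, −78 → 0 °C; then 11, −78 → 0 °C; pH 7 buffer, MeOH, H2O2
Reagents that add atoms: none
Why: Evans syn-aldol through the (Z)-dibutylboron enolate and a Zimmerman–Traxler chair in which the (S)-benzyl group of the auxiliary blocks one enolate face, which sets the α-carbon (the later benzofuran C3); the syn carbinol centre is formed as well but is not needed later.

Step 7
Reactants: 13 the Evans syn-aldol adduct
Product: 14 (1S,2R)-2-[4-(hydroxymethyl)-2,6-bis(methoxymethoxy)phenyl]-1-{3-methoxy-4-[tri(propan-2-yl)silyloxy]phenyl}propane-1,3-diol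
Conditions: LiAlH4, THF, 0 °C
Reagents that add atoms: none
Why: Hydride reduction that cleaves the exocyclic imide carbonyl to the primary alcohol (releasing the auxiliary) and reduces the methyl benzoate to the benzylic alcohol in the same operation, fast enough at 0 °C to outrun retro-aldol cleavage.

Step 8
Reactants: 14 (1S,2R)-2-[4-(hydroxymethyl)-2,6-bis(methoxymethoxy)phenyl]-1-{3-methoxy-4-[tri(propan-2-yl)silyloxy]phenyl}propane-1,3-diol
Product: 16 (2S,3R)-3,6-bis(hydroxymethyl)-2-{3-methoxy-4-[tri(propan-2-yl)silyloxy]phenyl}-2,3-dihydro-1-benzofuran-4-ol, via diphenol triol 15 (not isolated)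
Conditions: HCl (3 M), MeOH/THF, 40 °C
Reagents that add atoms: none
Why: Acidic acetal cleavage of both MOM ethers followed by SN1 cycloetherification, in which the p-silyloxybenzylic carbinol ionises and a phenol closes the five-membered ring (the two ortho hydroxyls are homotopic, so either gives the same product); the aryl group takes the face anti to the C3 hydroxymethyl group, which is also the thermodynamic 2,3-trans arrangement, so C2 follows from the auxiliary-set C3 whatever the carbinol configuration.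

Step 9
Reactants: 16 (2S,3R)-3,6-bis(hydroxymethyl)-2-{3-methoxy-4-[tri(propan-2-yl)silyloxy]phenyl}-2,3-dihydro-1-benzofuran-4-ol
Product: 17 [(2S,3R)-4-methoxy-2-{3-methoxy-4-[tri(propan-2-yl)silyloxy]phenyl}-2,3-dihydro-1-benzofuran-3,6-diyl]dimethanol
Conditions: MeI, K2CO3, acetone, rt
Reagents that add atoms: iodomethane CI
Why: Williamson O-methylation that is chemoselective for the phenol, since carbonate deprotonates only the phenolic OH and the anhydrous aprotic medium should leave the aryl silyl ether intact.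

Step 10
Reactants: 17 [(2S,3R)-4-methoxy-2-{3-methoxy-4-[tri(propan-2-yl)silyloxy]phenyl}-2,3-dihydro-1-benzofuran-3,6-diyl]dimethanol
Product: 18 (2S,3R)-3-(hydroxymethyl)-4-methoxy-2-{3-methoxy-4-[tri(propan-2-yl)silyloxy]phenyl}-2,3-dihydro-1-benzofuran-6-carbaldehyde
Conditions: MnO2, CH2Cl2, rt
Reagents that add atoms: none
Why: Manganese dioxide oxidation, selective for the benzylic alcohol over the aliphatic primary alcohol.

Step 11
Reactants: 18 (2S,3R)-3-(hydroxymethyl)-4-methoxy-2-{3-methoxy-4-[tri(propan-2-yl)silyloxy]phenyl}-2,3-dihydro-1-benzofuran-6-carbaldehyde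
Product: 19 [(2S,3R)-6-(1,3-dithian-2-yl)-4-methoxy-2-{3-methoxy-4-[tri(propan-2-yl)silyloxy]phenyl}-2,3-dihydro-1-benzofuran-3-yl]methanol
Conditions: HS(CH2)3SH, BF3·OEt2 (cat.), CH2Cl2, 0 °C
Reagents that add atoms: propane-1,3-dithiol SCCCS
Why: Lewis-acid-catalysed dithioacetalisation of the aryl aldehyde, which turns the future benzylic CH2 into an acyl-anion equivalent; brief cold exposure should spare the benzylic ring ether.

Step 12
Reactants: 19 [(2S,3R)-6-(1,3-dithian-2-yl)-4-methoxy-2-{3-methoxy-4-[tri(propan-2-yl)silyloxy]phenyl}-2,3-dihydro-1-benzofuran-3-yl]methanol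
Product: 20 2-[(2S,3R)-4-methoxy-2-{3-methoxy-4-[tri(propan-2-yl)silyloxy]phenyl}-3-{[tri(propan-2-yl)silyloxy]methyl}-2,3-dihydro-1-benzofuran-6-yl]-1,3-dithiane
Conditions: TIPSOTf, 2,6-lutidine, CH2Cl2, 0 °C
Reagents that add atoms: tri(propan-2-yl)silyl trifluoromethanesulfonate CC(C)[Si](C(C)C)(C(C)C)OS(=O)(=O)C(F)(F)F
Why: Silylation of the primary alcohol so that the only acidic C–H or O–H left for the organolithium step is the dithiane C–H.

Step 13
Reactants: 21 isovanillin (3-hydroxy-4-methoxybenzaldehyde)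
Product: 22 4-methoxy-3-[tri(propan-2-yl)silyloxy]benzaldehyde
Conditions: TIPSCl, imidazole, DMF, rt
Reagents that add atoms: chlorotri(propan-2-yl)silane CC(C)[Si](Cl)(C(C)C)C(C)C
Why: Phenol silylation, giving the third component with the same fluoride-labile protecting group as the other hydroxyls.

Step 14
Reactants: 23 5-hydroxyfuran-2(5H)-one; 24 (+)-menthol [(1S,2R,5S)-5-methyl-2-(propan-2-yl)cyclohexan-1-ol]
Product: 25 (5S)-5-{[(1S,2R,5S)-5-methyl-2-(propan-2-yl)cyclohexyl]oxy}furan-2(5H)-one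
Conditions: CSA (cat.), toluene, reflux (Dean–Stark); crystallisation from petroleum ether
Reagents that add atoms: none
Why: Acid-catalysed acetalisation of the pseudo-acid; the two C5 epimers interconvert under the acid and the (5S) d-menthyl epimer is the one expected to crystallise, mirroring the known l-menthyl/(5R) series.

Step 15
Reactants: 20 2-[(2S,3R)-4-methoxy-2-{3-methoxy-4-[tri(propan-2-yl)silyloxy]phenyl}-3-{[tri(propan-2-yl)silyloxy]methyl}-2,3-dihydro-1-benzofuran-6-yl]-1,3-dithiane; 25 (5S)-5-(d-menthyloxy)furan-2(5H)-one; 22 4-methoxy-3-[tri(propan-2-yl)silyloxy]benzaldehyde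
Product: 28 (3R,4S,5S)-3-(hydroxy{4-methoxy-3-[tri(propan-2-yl)silyloxy]phenyl}methyl)-4-{2-[(2S,3R)-dihydrobenzofuran-6-yl]-1,3-dithian-2-yl}-5-(d-menthyloxy)oxolan-2-one (dihydrobenzofuranyl group as in 20; epimers at the carbinol carbon), via lithiated dithiane 26 (not isolated), via lithium lactone enolate 27 (not isolated)
Conditions: n-BuLi, THF, −78 °C; 25, −78 °C; then 22, −78 → −50 °C; aq NH4Cl
Reagents that add atoms: none
Why: n-BuLi removes the dithiane C–H (the most acidic site of 20) to give carbanion 26, which adds 1,4 to butenolide 25 and forms the bond between the future benzylic carbon and the future oxolane C4; the resulting lactone enolate 27 is then intercepted by aldehyde 22 in a lithium aldol reaction. The closest known reaction type is the tandem conjugate addition–aldol of lithiated aryl dithioacetals to 5-alkoxyfuran-2(5H)-ones used for lignan lactones. No ring is closed in this step; the carbons it assembles are closed to the oxolane in step 18. The lactone C4 centre is set by addition anti to the menthyloxy group on C5 (auxiliary control), the C3 centre by approach of the aldehyde anti to the new bulky C4 substituent (3,4-trans), and the carbinol carbon is not controlled and need not be. The step needs 1,4- over 1,2-addition, secured by the soft, hindered sulfur-stabilised carbanion at low temperature; it needs metalation at the dithiane and not on the rings, secured by the acidity of the 2-aryl-dithiane C–H; and it needs face selectivity, secured by the acetal substituent next to the β-carbon.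

Step 16
Reactants: 28 the three-component adduct
Product: 29 (3R,4S,5S)-3-(hydroxy{4-methoxy-3-[tri(propan-2-yl)silyloxy]phenyl}methyl)-4-{[(2S,3R)-dihydrobenzofuran-6-yl]methyl}-5-(d-menthyloxy)oxolan-2-one (dihydrobenzofuranyl group as in 20; epimers at the carbinol carbon)
Conditions: Raney Ni (W-2), EtOH, rt
Reagents that add atoms: none
Why: Raney nickel desulfurisation of the dithioketal (Mozingo-type reduction) converts the acyl-anion carbon into the benzylic CH2; room temperature is chosen to spare the benzylic C–O bonds, the silyl ethers and the lactone acetal.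

Step 17
Reactants: 29 the desulfurised lactone acetal
Product: 30 (2S,3S)-2-(hydroxy{4-methoxy-3-[tri(propan-2-yl)silyloxy]phenyl}methyl)-3-{[(2S,3R)-dihydrobenzofuran-6-yl]methyl}butane-1,4-diol (dihydrobenzofuranyl group as in 20; epimers at the carbinol carbon)
Conditions: LiAlH4, THF, 0 °C → rt
Reagents that add atoms: none
Why: Hydride reduction of the pseudo-ester: the lactone carbonyl goes to CH2OH, the liberated hemiacetal alkoxide collapses to the aldehyde with loss of menthoxide and is reduced in turn, so both ring carbons emerge as primary alcohols and the two backbone stereocentres are untouched.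

Step 18
Reactants: 30 the triol
Product: 31 [(2R,3S,4S)-2-{4-methoxy-3-[tri(propan-2-yl)silyloxy]phenyl}-4-{[(2S,3R)-dihydrobenzofuran-6-yl]methyl}oxolan-3-yl]methanol (dihydrobenzofuranyl group as in 20)
Conditions: CSA (cat.), CH2Cl2, 0 °C → rt, quenched (Et3N) as soon as 30 is consumed
Reagents that add atoms: none
Why: Acid-catalysed SN1 cycloetherification: the p-methoxybenzylic carbinol ionises and the primary hydroxyl that is 1,4 to it closes the five-membered ring (the other primary hydroxyl could only give an oxetane), with the aryl group ending trans to the neighbouring hydroxymethyl group by anti attack and thermodynamic preference, so both carbinol epimers converge on oxolane C2 = R; catalytic acid, low temperature and an early quench are meant to keep the cation from Friedel–Crafts closure onto the benzofuran ring.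

Step 19
Reactants: 31 the tris-TIPS ether
Product: 32 5-[(2R,3S,4S)-3-(hydroxymethyl)-4-{[(2S,3R)-2-(4-hydroxy-3-methoxyphenyl)-3-(hydroxymethyl)-4-methoxy-2,3-dihydro-1-benzofuran-6-yl]methyl}oxolan-2-yl]-2-methoxyphenol (CNP0242386.1)
Conditions: TBAF, THF, 0 °C → rt; aq NH4Cl
Reagents that add atoms: none
Why: Fluoride-mediated desilylation removes the two aryl and one primary alkyl TIPS ethers under conditions that cannot ionise either benzylic ether, so no stereocentre is at risk.

**Compound list**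
1 | methyl 4-bromo-3,5-dihydroxybenzoate | COC(=O)c1cc(O)c(Br)c(O)c1 | starting material
2 | methyl 4-bromo-3,5-bis(methoxymethoxy)benzoate | COCOc1cc(C(=O)OC)cc(OCOC)c1Br | intermediate
3 | benzyl bromoacetate | BrCC(=O)OCc1ccccc1 | starting material
4 | bromo[2-(benzyloxy)-2-oxoethyl]zinc (Reformatsky reagent) | Br[Zn]CC(=O)OCc1ccccc1 | intermediate (not isolated)
5 | benzyl 2-[4-(methoxycarbonyl)-2,6-bis(methoxymethoxy)phenyl]acetate | COCOc1cc(C(=O)OC)cc(OCOC)c1CC(=O)OCc1ccccc1 | intermediate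
6 | 2-[4-(methoxycarbonyl)-2,6-bis(methoxymethoxy)phenyl]acetic acid | COCOc1cc(C(=O)OC)cc(OCOC)c1CC(=O)O | intermediate
7 | (S)-4-benzyl-1,3-oxazolidin-2-one | O=C1N[C@@H](Cc2ccccc2)CO1 | starting material
8 | mixed anhydride of 6 with pivalic acid | COCOc1cc(C(=O)OC)cc(OCOC)c1CC(=O)OC(=O)C(C)(C)C | intermediate (not isolated)
9 | methyl 4-{2-[(4S)-4-benzyl-2-oxo-1,3-oxazolidin-3-yl]-2-oxoethyl}-3,5-bis(methoxymethoxy)benzoate | COCOc1cc(C(=O)OC)cc(OCOC)c1CC(=O)N1C(=O)OC[C@@H]1Cc1ccccc1 | intermediate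
10 | vanillin | COc1cc(C=O)ccc1O | starting material
11 | 3-methoxy-4-[tri(propan-2-yl)silyloxy]benzaldehyde | COc1cc(C=O)ccc1O[Si](C(C)C)(C(C)C)C(C)C | intermediate
12 | (Z)-dibutylboron enolate of 9 | CCCCB(CCCC)O/C(=C\c1c(OCOC)cc(C(=O)OC)cc1OCOC)N1C(=O)OC[C@@H]1Cc1ccccc1 | intermediate (not isolated)
13 | (4S)-4-benzyl-3-[(2S,3S)-3-hydroxy-2-[4-(methoxycarbonyl)-2,6-bis(methoxymethoxy)phenyl]-3-{3-methoxy-4-[tri(propan-2-yl)silyloxy]phenyl}propanoyl]-1,3-oxazolidin-2-one | O=C1OC[C@H](Cc2ccccc2)N1C(=O)[C@@H](c1c(OCOC)cc(C(=O)OC)cc1OCOC)[C@H](O)c1ccc(O[Si](C(C)C)(C(C)C)C(C)C)c(OC)c1 | intermediate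
14 | (1S,2R)-2-[4-(hydroxymethyl)-2,6-bis(methoxymethoxy)phenyl]-1-{3-methoxy-4-[tri(propan-2-yl)silyloxy]phenyl}propane-1,3-diol | OC[C@@H](c1c(OCOC)cc(CO)cc1OCOC)[C@H](O)c1ccc(O[Si](C(C)C)(C(C)C)C(C)C)c(OC)c1 | intermediate
15 | (1S,2R)-2-[2,6-dihydroxy-4-(hydroxymethyl)phenyl]-1-{3-methoxy-4-[tri(propan-2-yl)silyloxy]phenyl}propane-1,3-diol | OC[C@@H](c1c(O)cc(CO)cc1O)[C@H](O)c1ccc(O[Si](C(C)C)(C(C)C)C(C)C)c(OC)c1 | intermediate (not isolated)
16 | (2S,3R)-3,6-bis(hydroxymethyl)-2-{3-methoxy-4-[tri(propan-2-yl)silyloxy]phenyl}-2,3-dihydro-1-benzofuran-4-ol | OCc1cc(O)c2c(c1)O[C@H](c1ccc(O[Si](C(C)C)(C(C)C)C(C)C)c(OC)c1)[C@H]2CO | intermediate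
17 | [(2S,3R)-4-methoxy-2-{3-methoxy-4-[tri(propan-2-yl)silyloxy]phenyl}-2,3-dihydro-1-benzofuran-3,6-diyl]dimethanol | OCc1cc(OC)c2c(c1)O[C@H](c1ccc(O[Si](C(C)C)(C(C)C)C(C)C)c(OC)c1)[C@H]2CO | intermediate
18 | (2S,3R)-3-(hydroxymethyl)-4-methoxy-2-{3-methoxy-4-[tri(propan-2-yl)silyloxy]phenyl}-2,3-dihydro-1-benzofuran-6-carbaldehyde | O=Cc1cc(OC)c2c(c1)O[C@H](c1ccc(O[Si](C(C)C)(C(C)C)C(C)C)c(OC)c1)[C@H]2CO | intermediate
19 | [(2S,3R)-6-(1,3-dithian-2-yl)-4-methoxy-2-{3-methoxy-4-[tri(propan-2-yl)silyloxy]phenyl}-2,3-dihydro-1-benzofuran-3-yl]methanol | S1CCCSC1c1cc(OC)c2c(c1)O[C@H](c1ccc(O[Si](C(C)C)(C(C)C)C(C)C)c(OC)c1)[C@H]2CO | intermediate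
20 | 2-[(2S,3R)-4-methoxy-2-{3-methoxy-4-[tri(propan-2-yl)silyloxy]phenyl}-3-{[tri(propan-2-yl)silyloxy]methyl}-2,3-dihydro-1-benzofuran-6-yl]-1,3-dithiane | S1CCCSC1c1cc(OC)c2c(c1)O[C@H](c1ccc(O[Si](C(C)C)(C(C)C)C(C)C)c(OC)c1)[C@H]2CO[Si](C(C)C)(C(C)C)C(C)C | intermediate
21 | isovanillin | COc1ccc(C=O)cc1O | starting material
22 | 4-methoxy-3-[tri(propan-2-yl)silyloxy]benzaldehyde | COc1ccc(C=O)cc1O[Si](C(C)C)(C(C)C)C(C)C | intermediate
23 | 5-hydroxyfuran-2(5H)-one | OC1OC(=O)C=C1 | starting material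
24 | (+)-menthol, (1S,2R,5S) | CC(C)[C@H]1CC[C@H](C)C[C@@H]1O | starting material
25 | (5S)-5-{[(1S,2R,5S)-5-methyl-2-(propan-2-yl)cyclohexyl]oxy}furan-2(5H)-one | O=C1C=C[C@@H](O[C@H]2C[C@@H](C)CC[C@@H]2C(C)C)O1 | intermediate
26 | 2-lithio derivative of dithiane 20 | [Li]C1(SCCCS1)c1cc(OC)c2c(c1)O[C@H](c1ccc(O[Si](C(C)C)(C(C)C)C(C)C)c(OC)c1)[C@H]2CO[Si](C(C)C)(C(C)C)C(C)C | intermediate (not isolated)
27 | lithium enolate of the (4S,5S) 1,4-adduct of 26 to 25 | [Li]OC1=C[C@H](C2(SCCCS2)c2cc(OC)c3c(c2)O[C@H](c2ccc(O[Si](C(C)C)(C(C)C)C(C)C)c(OC)c2)[C@H]3CO[Si](C(C)C)(C(C)C)C(C)C)[C@@H](O[C@H]2C[C@@H](C)CC[C@@H]2C(C)C)O1 | intermediate (not isolated)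
28 | (3R,4S,5S)-3-(hydroxy{4-methoxy-3-[tri(propan-2-yl)silyloxy]phenyl}methyl)-4-{2-[(2S,3R)-dihydrobenzofuran-6-yl of 20]-1,3-dithian-2-yl}-5-(d-menthyloxy)oxolan-2-one, carbinol epimers | O=C1O[C@H](O[C@H]2C[C@@H](C)CC[C@@H]2C(C)C)[C@@H](C2(SCCCS2)c2cc(OC)c3c(c2)O[C@H](c2ccc(O[Si](C(C)C)(C(C)C)C(C)C)c(OC)c2)[C@H]3CO[Si](C(C)C)(C(C)C)C(C)C)[C@@H]1C(O)c1ccc(OC)c(O[Si](C(C)C)(C(C)C)C(C)C)c1 | intermediate
29 | (3R,4S,5S)-3-(hydroxy{4-methoxy-3-[tri(propan-2-yl)silyloxy]phenyl}methyl)-4-{[(2S,3R)-dihydrobenzofuran-6-yl of 20]methyl}-5-(d-menthyloxy)oxolan-2-one, carbinol epimers | O=C1O[C@H](O[C@H]2C[C@@H](C)CC[C@@H]2C(C)C)[C@@H](Cc2cc(OC)c3c(c2)O[C@H](c2ccc(O[Si](C(C)C)(C(C)C)C(C)C)c(OC)c2)[C@H]3CO[Si](C(C)C)(C(C)C)C(C)C)[C@@H]1C(O)c1ccc(OC)c(O[Si](C(C)C)(C(C)C)C(C)C)c1 | intermediate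
30 | (2S,3S)-2-(hydroxy{4-methoxy-3-[tri(propan-2-yl)silyloxy]phenyl}methyl)-3-{[(2S,3R)-dihydrobenzofuran-6-yl of 20]methyl}butane-1,4-diol, carbinol epimers | OC[C@@H](Cc1cc(OC)c2c(c1)O[C@H](c1ccc(O[Si](C(C)C)(C(C)C)C(C)C)c(OC)c1)[C@H]2CO[Si](C(C)C)(C(C)C)C(C)C)[C@@H](CO)C(O)c1ccc(OC)c(O[Si](C(C)C)(C(C)C)C(C)C)c1 | intermediate
31 | tris-TIPS ether of the target: [(2R,3S,4S)-2-{4-methoxy-3-[tri(propan-2-yl)silyloxy]phenyl}-4-{[(2S,3R)-dihydrobenzofuran-6-yl of 20]methyl}oxolan-3-yl]methanol | COc1ccc([C@@H]2OC[C@@H](Cc3cc(OC)c4c(c3)O[C@H](c3ccc(O[Si](C(C)C)(C(C)C)C(C)C)c(OC)c3)[C@H]4CO[Si](C(C)C)(C(C)C)C(C)C)[C@H]2CO)cc1O[Si](C(C)C)(C(C)C)C(C)C | intermediate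
32 | 5-[(2R,3S,4S)-3-(hydroxymethyl)-4-{[(2S,3R)-2-(4-hydroxy-3-methoxyphenyl)-3-(hydroxymethyl)-4-methoxy-2,3-dihydro-1-benzofuran-6-yl]methyl}oxolan-2-yl]-2-methoxyphenol | COc1ccc([C@@H]2OC[C@@H](Cc3cc(OC)c4c(c3)O[C@H](c3ccc(O)c(OC)c3)[C@H]4CO)[C@H]2CO)cc1O | target

Total steps: 19
Longest linear sequence: 16 steps (steps 1–4, 6–12, 15–19)

**Steps most likely to fail**

Step 15. After the conjugate addition, the crowded lithium enolate may be protonated, or may expel the dithiane anion again on warming, before the electron-rich aldehyde is taken up, so the third component is incorporated incompletely; 1,2-addition to the lactone carbonyl is a second loss channel. Fallback: set out from 20 and 25, run the conjugate addition alone and quench at −78 °C with acetic acid to isolate the (4S,5S) Michael adduct lactone F1. The α-carbanion of F1 is then regenerated in a separate operation (LDA, THF, −78 °C, then ZnCl2) and the zinc enolate is condensed with 22, again anti to the C4 substituent. This two-stage sequence comes back to the route at 28.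

Step 18. The benzylic cation may be diverted into intramolecular Friedel–Crafts alkylation of the electron-rich benzofuran ring at the positions flanking the benzylic CH2, and the product oxolane may re-ionise under the acid, which funnels material toward an aryltetralin. Fallback: a closure that never places a cation at the aryl-bearing carbon, setting out from 29.
- Dess–Martin oxidation of the carbinol mixture gives the single aroyl lactone F2.
- Chelation-controlled reduction (Zn(BH4)2, Et2O, −20 °C) gives the syn carbinol F3, with the carbinol carbon R.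
- Mild acid-catalysed methanolysis of the pseudo-ester (CSA cat., MeOH, rt) lets the carbinol oxygen capture the acetal carbon, with retention at the carbinol, to give the oxolane methyl acetal ester F4.
- Anomeric reduction (Et3SiH, BF3·OEt2, CH2Cl2, −78 °C) removes the acetal oxygen to give the oxolane ester F5.
- LiAlH4 reduction of the ester comes back to the route at 31.

Step 2. Oxidative addition and transmetalation at the doubly ortho-alkoxylated C–Br bond may be slow, so that protodebromination of the arene and self-condensation of the zinc enolate outrun the coupling. Fallback: set out from 2 and install the two carbons by Stille allylation (allyltributylstannane, Pd(PPh3)4, DMF, 90 °C) to give the allyl arene F6. Ozonolysis (O3, CH2Cl2/MeOH, −78 °C; PPh3) gives the arylacetaldehyde F7, and Pinnick oxidation (NaClO2, NaH2PO4, 2-methyl-2-butene, t-BuOH/H2O) comes back to the route at 6.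

Further compounds
F1 | step 15 | (4S,5S)-4-{2-[(2S,3R)-dihydrobenzofuran-6-yl of 20]-1,3-dithian-2-yl}-5-(d-menthyloxy)oxolan-2-one | O=C1O[C@H](O[C@H]2C[C@@H](C)CC[C@@H]2C(C)C)[C@@H](C2(SCCCS2)c2cc(OC)c3c(c2)O[C@H](c2ccc(O[Si](C(C)C)(C(C)C)C(C)C)c(OC)c2)[C@H]3CO[Si](C(C)C)(C(C)C)C(C)C)C1
F2 | step 18 | (3R,4S,5S)-3-{4-methoxy-3-[tri(propan-2-yl)silyloxy]benzoyl}-4-{[(2S,3R)-dihydrobenzofuran-6-yl of 20]methyl}-5-(d-menthyloxy)oxolan-2-one | O=C1O[C@H](O[C@H]2C[C@@H](C)CC[C@@H]2C(C)C)[C@@H](Cc2cc(OC)c3c(c2)O[C@H](c2ccc(O[Si](C(C)C)(C(C)C)C(C)C)c(OC)c2)[C@H]3CO[Si](C(C)C)(C(C)C)C(C)C)[C@@H]1C(=O)c1ccc(OC)c(O[Si](C(C)C)(C(C)C)C(C)C)c1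
F3 | step 18 | (3R,4S,5S)-3-[(R)-hydroxy{4-methoxy-3-[tri(propan-2-yl)silyloxy]phenyl}methyl]-4-{[(2S,3R)-dihydrobenzofuran-6-yl of 20]methyl}-5-(d-menthyloxy)oxolan-2-one | O=C1O[C@H](O[C@H]2C[C@@H](C)CC[C@@H]2C(C)C)[C@@H](Cc2cc(OC)c3c(c2)O[C@H](c2ccc(O[Si](C(C)C)(C(C)C)C(C)C)c(OC)c2)[C@H]3CO[Si](C(C)C)(C(C)C)C(C)C)[C@@H]1[C@@H](O)c1ccc(OC)c(O[Si](C(C)C)(C(C)C)C(C)C)c1
F4 | step 18 | methyl (2R,3R,4S)-5-methoxy-2-{4-methoxy-3-[tri(propan-2-yl)silyloxy]phenyl}-4-{[(2S,3R)-dihydrobenzofuran-6-yl of 20]methyl}oxolane-3-carboxylate (C5 anomers) | COc1ccc([C@@H]2OC(OC)[C@@H](Cc3cc(OC)c4c(c3)O[C@H](c3ccc(O[Si](C(C)C)(C(C)C)C(C)C)c(OC)c3)[C@H]4CO[Si](C(C)C)(C(C)C)C(C)C)[C@H]2C(=O)OC)cc1O[Si](C(C)C)(C(C)C)C(C)C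
F5 | step 18 | methyl (2R,3R,4S)-2-{4-methoxy-3-[tri(propan-2-yl)silyloxy]phenyl}-4-{[(2S,3R)-dihydrobenzofuran-6-yl of 20]methyl}oxolane-3-carboxylate | COc1ccc([C@@H]2OC[C@@H](Cc3cc(OC)c4c(c3)O[C@H](c3ccc(O[Si](C(C)C)(C(C)C)C(C)C)c(OC)c3)[C@H]4CO[Si](C(C)C)(C(C)C)C(C)C)[C@H]2C(=O)OC)cc1O[Si](C(C)C)(C(C)C)C(C)C
F6 | step 2 | methyl 3,5-bis(methoxymethoxy)-4-(prop-2-en-1-yl)benzoate | COCOc1cc(C(=O)OC)cc(OCOC)c1CC=C
F7 | step 2 | methyl 3,5-bis(methoxymethoxy)-4-(2-oxoethyl)benzoate | COCOc1cc(C(=O)OC)cc(OCOC)c1CC=O
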